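1. Look into the vessel: starting complex turns into complex with one exchanged, and in the oak run the second stalls while the first keeps falling. Write c(start) and c(one) for these two, in percent of the starting complex charged.

the same everywhere: starting complex 0.50 M
- oak: incoming ligand 0.65 M; temperature −20 °C; the very flask that is asked about, followed so far
- ash: incoming ligand 0.44 M; temperature −14 °C; run made earlier
- flask: incoming ligand 0.650 M; temperature −20 °C; time 1.0 h

| run | time / min | complex with one exchanged / % | starting complex / % |
|---|---|---|---|
| oak | 3.00 | 5 | 91 |
| oak | 10.0 | 14 | 70 |
| oak | 15.0 | 16 | 60 |
| oak | 25.0 | 26 | 49 |
| oak | 40.0 | 24 | 41 |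
| ash | 4.00 | 10 | 79 |
| ash | 8.00 | 13 | 66 |
| ash | 12.0 | 16 | 59 |
| ash | 15.0 | 22 | 53 |
| ash | 20.0 | 22 | 49 |

(each reading ± 1.5 percentage points)

- ochre: at 1.0 h add incoming ligand, 100% of the amount charged, then wait 1.0 h
- green: at 1.0 h raise the temperature by 25 K, then wait 1.0 h
- amber: at 1.0 h take out 90% of the complex with one exchanged then present, then wait 1.0 h
- violet: change nothing and wait 1.0 h more

- removed complex with one exchanged is counted in
- additions bring no volume worth counting

* complex with one exchanged, in percent of the starting complex first charged, at 1.0 h
* which option adds most complex with one exchanged ("none" when 2 percentage points or less is all one gets) (ochre / green / amber / violet / none)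
* complex with one exchanged present, with what was taken out counted in, in percent of the starting complex first charged, after green
* complex with one exchanged present, with what was taken out counted in, in percent of the starting complex first charged, after amber

2. Assume that c(one) is lost by reaction with the same incoming ligand that makes it. Making then goes with c(start) times ligand and loss with c(one) times ligand, so the ligand cancels. The last two oak readings of c(one), 26% and 24%, are flat within the scatter of 1.5 percentage points, and their ratios to c(start) average 0.558. Take this reading as the value of c(one)/c(start) at which making equals loss, the turning ratio, a selectivity factor in the usual term. The warmer ash run, with less ligand, reads 0.449 at its end.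

3. Way one: let the oak plateau stand, which gives 25.0% at 1.0 h.

4. Way two: continue the last proportional fall of c(start) to 32.3%, then multiply by the turning ratio. This gives a turning level of 18.0%.

5. The two part by 7 points, and way two cheats. The level sinks with c(start), while c(one) has to be used up to follow it, so on this reckoning it trails above the level. My own reckoning for the oak flask is therefore a little under the plateau. On this reckoning ochre and green hurry that fall in the oak flask. Taking out 90% of the plateau value leaves 2.50%, far under the level, so I expect c(one) to climb again, and I choose amber.

6. The forecast differs from this. It gives 30% (27% to 33%), 42% after green and 35% after amber, and its best option is ochre: “Ochre is the safest choice”.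

7. The flask gives 23.0% at 1.0 h, 21.1% after green and 29.6% after amber, and the best option is amber, with 6.6 points against −9.5 points for ochre.

    starting complex + incoming ligand → leaving ligand + complex with one exchanged (k = 5.67 × 10⁻⁴ /M/s, Ea = 60.0 kJ/mol)
    complex with one exchanged + incoming ligand → leaving ligand + complex with two exchanged (k = 8.87 × 10⁻⁴ /M/s, Ea = 65.0 kJ/mol)
    complex with two exchanged + incoming ligand → leaving ligand + complex with three exchanged (k = 0.00180 /M/s, Ea = 51.0 kJ/mol)
    crystals ⇌ leaving ligand, rate k4*(cs4 - [leaving ligand]) while solid is left; crystals form when [leaving ligand] > cs4 (solubility = 0.250 M, k = 0.0270 /s)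
    starting complex ⇌ dormant form (K = 0.636, k = 2.60 × 10⁻⁴ /s, Ea = 79.0 kJ/mol, ΔH = −35.0 kJ/mol)
    (constants at −20 °C)

At 15.1 min the oak flask makes complex with one exchanged 2.15 times faster than it uses it, net of each step. By 1.0 h its ratio of 0.725 stands above the turning ratio, and violet brings −1.8 points.

8. Now take the same flask with 2.6 M of incoming ligand, where c(start) is 4.28% at 1.0 h. The turning ratio puts the level at 2.39%, so expect c(one) low and trailing above it. The computed value is 4.64%.

(The earlier runs and the new flask were computed for an exercise, and the scatter is random.)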